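**Earlier runs.** Substrate is the limiting reagent in the flask, at 0.25 M against 0.500 M of reagent.

| flask | substrate | reagent | remark | time |
|---|---|---|---|---|
| oak | 0.12 M | 0.50 M (fed, over 15 min) | run made earlier |  |
| maple | 0.50 M | 0.50 M (fed, over 15 min) | run made earlier |  |
| flask | 0.25 M | 0.500 M (fed, over 15 min) |  | 20 h |

| run | time / h | target / % | substrate / % |
|---|---|---|---|
| oak | 2.00 | 19.4 | 53.2 |
| oak | 5.00 | 42.4 | 28.0 |
| oak | 10.0 | 58.5 | 10.2 |
| oak | 15.0 | 64.3 | 3.3 |
| oak | 20.0 | 66.2 | 1.5 |
| maple | 4.00 | 30.5 | 47.2 |
| maple | 8.00 | 43.6 | 31.4 |
| maple | 12.0 | 49.4 | 23.8 |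
| maple | 15.0 | 52.8 | 20.6 |
| maple | 20.0 | 56.5 | 16.0 |

(readings scatter by 0.5 percentage points)

- amount of target in percent of the substrate charged, at 4.0 h, 10 h and 20 h

- the analysis behind the earlier runs scatters by 0.5 percentage points, standard deviation

At 20.0 h the oak run has consumed nearly all its substrate, and its readings give 67.2%: target formed per substrate consumed, the target share φ (the selectivity). This is the ratio to watch on a repeat.

**Starting rate.** What follows is a separate reckoning, not the forecast's. Reading the substrate loss in the maple run as second order, with reagent used one for one, gives the flask an apparent starting rate w of 0.263 h⁻¹, as a fraction of the charged substrate per hour. The feed of 15 min is short against the 3.80 h of 1/w, so the charge is counted as present at once.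

**Accumulated slowing.** Integrated to 20 h, this law leaves 3.76% of the substrate in the flask. The fall in substrate takes 1.42 decades off the rate, more than the 0.285 decades taken off by the fall in reagent. Together they slow the rate by a factor of 51.3, to 0.00513 h⁻¹. In this reckoning the substrate loss in the flask is therefore nearly over by then, and φ times the substrate consumed gives 64.7% target.

**The forecast.** The forecast gives 32.5%, 55.5% and 65%, on the ground that “about two-thirds of the consumed substrate goes through a short-lived intermediate to target”.

**The result.** The flask gives 34.1%, 55.0% and 64.3%, so the forecast is right within the tolerance.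

    substrate + reagent ⇌ intermediate A (K = 1.26 M⁻¹, k = 3.84 × 10⁻⁴ M⁻¹ s⁻¹)
    intermediate A → target (k = 1.60 × 10⁻⁴ s⁻¹)
    intermediate A → intermediate B (k = 7.80 × 10⁻⁵ s⁻¹)
    reagent + intermediate B ⇌ intermediate C (K = 5.56 M⁻¹, k = 1.78 × 10⁻⁵ M⁻¹ s⁻¹)

**The branch.** At 20 h the flask shows a target share of 66.8%, close to φ. In the maple run, φ turns the substrate consumed into 56.5% target against 56.5% read. The passing of intermediate A into intermediate B is the main reason for the missing target, and the run without it shows a change that puts the forecast wrong: the flask then gives 91.6% in place of 64.3%.

(The runs were generated by integration with made-up constants, noise included.)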